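**Plan**
- With the arene numbered C1 (oxiranyl carbon), C4 (formyl carbon) and C6 (acyloxy carbon), the retrosynthesis cuts the ring bonds C1–C6 and C2–C3. Arene carbons C3–C6 then become C6, C5, C4 and C3 of a 2-pyrone that has lost its lactone bridge as CO2, and C1–C2 become a terminal alkyne.
- The feature that allows this is the substitution pattern of the benzene ring: an acceptor (CHO) para and an ester oxygen ortho to the quaternary oxirane carbon is what a 3-acyloxy-5-formyl-2-pyrone and a monosubstituted alkyne deliver.
- Alkyne arm: 2-bromoprop-2-en-1-ol is coupled with ethynyltrimethylsilane, epoxidised, acylated and C-desilylated.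
- Pyrone arm: coumalic acid is reduced to the aldehyde, brominated at C3, converted into the 3-hydroxy pyrone by borylation–oxidation and O-acylated.
- The arms are joined last: the benzene ring, the only ring formed in the convergent step, closes by [4+2] cycloaddition and aromatises by loss of CO2; the oxirane is made earlier and carried through.
- The single stereocentre (quaternary oxirane carbon, R in the target) is set by a Sharpless asymmetric epoxidation with L-(+)-diisopropyl tartrate and is not touched afterwards.

Key step: step 9

Assumption: the face selectivity of the titanium–tartrate epoxidation known for allyl and 2-alkylallyl alcohols is taken to hold for the 2-alkynyl allylic alcohol of step 2.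

Step 1
Reactants: 1 2-bromoprop-2-en-1-ol; 2 ethynyltrimethylsilane
Product: 3 2-methylidene-4-(trimethylsilyl)but-3-yn-1-ol
Conditions: PdCl2(PPh3)2 (2 mol %), CuI (4 mol %), Et3N, THF, rt to 40 °C
Reagents that add atoms: ethynyltrimethylsilane (2), C#C[Si](C)(C)C
Why: Sonogashira coupling of the alkenyl bromide with the terminal alkyne takes place at the C–Br bond only, tolerates the free allylic hydroxyl and creates no stereocentre.

Step 2
Reactants: 3 2-methylidene-4-(trimethylsilyl)but-3-yn-1-ol
Product: 4 [(2S)-2-[(trimethylsilyl)ethynyl]oxiran-2-yl]methanol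
Conditions: Ti(OiPr)4 (10 mol %), L-(+)-diisopropyl tartrate (12 mol %), t-BuOOH (anhydrous), 4 Å molecular sieves, CH2Cl2, −20 °C
Reagents that add atoms: tert-butyl hydroperoxide, CC(C)(C)OO
Why: In this Sharpless asymmetric epoxidation of a 2-substituted allylic alcohol the titanium–(2R,3R)-tartrate complex binds the hydroxyl and delivers the peroxide oxygen to the alkene face that gives (S)-glycidol from allyl alcohol, which sets the quaternary oxirane carbon as S (alkynyl group lowest in priority), while catalytic titanium with molecular sieves at low temperature limits opening of the tertiary propargylic oxirane.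

Step 3
Reactants: 4 [(2S)-2-[(trimethylsilyl)ethynyl]oxiran-2-yl]methanol; 5 3-methylbutanoyl chloride
Product: 6 [(2R)-2-[(trimethylsilyl)ethynyl]oxiran-2-yl]methyl 3-methylbutanoate
Conditions: Et3N, DMAP (cat.), CH2Cl2, 0 °C
Reagents that add atoms: 3-methylbutanoyl chloride (5), CC(C)CC(Cl)=O
Why: DMAP-catalysed O-acylation of the primary alcohol leaves the oxirane untouched under cold, non-aqueous conditions (no Payne-type migration), and the descriptor changes from S to R only because the acyloxymethyl arm now outranks the ring methylene.

Step 4
Reactants: 6 [(2R)-2-[(trimethylsilyl)ethynyl]oxiran-2-yl]methyl 3-methylbutanoate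
Product: 7 [(2R)-2-ethynyloxiran-2-yl]methyl 3-methylbutanoate
Conditions: Bu4NF, AcOH, THF, 0 °C
Reagents that add atoms: none
Why: Fluoride-induced protodesilylation of the alkynylsilane is fast at 0 °C, and the acetic acid buffer keeps the medium non-basic so that the ester is not cleaved and the oxirane is not opened.

Step 5
Reactants: 8 coumalic acid (2-oxo-2H-pyran-5-carboxylic acid)
Product: 10 2-oxo-2H-pyran-5-carbaldehyde, via 2-oxo-2H-pyran-5-carbonyl chloride 9 (not isolated)
Conditions: (COCl)2, DMF (cat.), CH2Cl2, rt; evaporate; then Bu3SnH (slow addition), Pd(PPh3)4 (2 mol %), THF, rt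
Reagents that add atoms: none
Why: Acid chloride formation followed by palladium-catalysed tin hydride reduction stops at the aldehyde because oxidative addition of the acyl chloride to zerovalent palladium is far faster than any hydride transfer to the pyrone ring.

Step 6
Reactants: 10 2-oxo-2H-pyran-5-carbaldehyde
Product: 11 3-bromo-2-oxo-2H-pyran-5-carbaldehyde
Conditions: Br2, CH2Cl2, 0 °C to rt, dark; then Et3N, 0 °C
Reagents that add atoms: bromine, BrBr
Why: Electrophilic bromination by addition–elimination occurs at C3, the only unsubstituted nucleophilic position of a 5-substituted 2-pyrone (α to the lactone carbonyl and conjugated with the ring oxygen), as it does with coumalate esters.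

Step 7
Reactants: 11 3-bromo-2-oxo-2H-pyran-5-carbaldehyde
Product: 13 3-hydroxy-2-oxo-2H-pyran-5-carbaldehyde, via pinacol boronate 12 (not isolated)
Conditions: B2pin2, PdCl2(dppf) (3 mol %), KOAc, 1,4-dioxane, 80 °C; then Me3NO (excess), rt; mildly acidic aqueous work-up
Reagents that add atoms: trimethylamine N-oxide, C[N+](C)(C)[O-]
Why: Miyaura borylation of the electron-poor alkenyl-type C3–Br bond under weakly basic conditions is followed in the same flask by amine N-oxide oxidation, in which the pyronyl carbon migrates from boron to oxygen, a neutral oxidation that spares the aldehyde and the hydroxide-sensitive pyrone.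

Step 8
Reactants: 13 3-hydroxy-2-oxo-2H-pyran-5-carbaldehyde; 5 3-methylbutanoyl chloride
Product: 14 5-formyl-2-oxo-2H-pyran-3-yl 3-methylbutanoate
Conditions: pyridine, CH2Cl2, 0 °C
Reagents that add atoms: 3-methylbutanoyl chloride (5), CC(C)CC(Cl)=O
Why: The enolic 3-hydroxyl of the pyrone is acidic and is O-acylated by the acid chloride with pyridine as a mild base, which gives the enol ester without exposing the ring to hydroxide or strongly nucleophilic amines.

Step 9
Reactants: 7 [(2R)-2-ethynyloxiran-2-yl]methyl 3-methylbutanoate; 14 5-formyl-2-oxo-2H-pyran-3-yl 3-methylbutanoate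
Product: 16 [(2R)-2-[4-formyl-2-(3-methylbutanoyloxy)phenyl]oxiran-2-yl]methyl 3-methylbutanoate, via bridged lactone cycloadduct 15 (not isolated)
Conditions: PhMe, 130 °C, sealed tube
Reagents that add atoms: none
Why: The electron-poor pyrone is the diene of an inverse-electron-demand Diels–Alder reaction in which the unsubstituted alkyne carbon, the more nucleophilic and less hindered terminus, bonds first to pyrone C6 (β to the formyl group, δ to the lactone carbonyl) and the substituted carbon then closes onto C3 to give the 2-oxabicyclo[2.2.2]octadienone 15. The benzene ring is thus closed by one intermolecular, concerted but asynchronous [4+2] cycloaddition that forms both new ring C–C bonds, and 15 then loses CO2 by an irreversible, aromatising retro-[4+2] reaction. The closest known chemistry is the thermal reaction of coumalate esters and other 5-acceptor 2-pyrones with terminal alkynes, which gives para-substituted benzoates. No stereocentre is created, since the bridgehead centres of 15 disappear on CO2 loss and the oxirane carbon takes part in no bond change and keeps its R configuration. The selectivity needed is regiochemical (formyl para and acyloxy ortho to the quaternary carbon), and it rests on the polarity match just described, on a formyl group that is a stronger acceptor than an ester, and on an asynchronous transition state that keeps the congested C3–alkyne bond long until late. Neutral aprotic heating should spare both esters, the aldehyde and the oxirane, and because the ring oxygen is acylated from the start, no free ortho-phenol that could attack the oxirane is ever present.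

**Compound list**
1 | 2-bromoprop-2-en-1-ol | OCC(Br)=C | starting material
2 | ethynyltrimethylsilane | C#C[Si](C)(C)C | starting material
3 | 2-methylidene-4-(trimethylsilyl)but-3-yn-1-ol | C=C(CO)C#C[Si](C)(C)C | intermediate
4 | [(2S)-2-[(trimethylsilyl)ethynyl]oxiran-2-yl]methanol | OC[C@@]1(C#C[Si](C)(C)C)CO1 | intermediate
5 | 3-methylbutanoyl chloride | CC(C)CC(Cl)=O | starting material
6 | [(2R)-2-[(trimethylsilyl)ethynyl]oxiran-2-yl]methyl 3-methylbutanoate | CC(C)CC(=O)OC[C@@]1(C#C[Si](C)(C)C)CO1 | intermediate
7 | [(2R)-2-ethynyloxiran-2-yl]methyl 3-methylbutanoate | CC(C)CC(=O)OC[C@@]1(C#C)CO1 | intermediate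
8 | coumalic acid (2-oxo-2H-pyran-5-carboxylic acid) | O=C(O)C1=COC(=O)C=C1 | starting material
9 | 2-oxo-2H-pyran-5-carbonyl chloride (not isolated) | O=C(Cl)C1=COC(=O)C=C1 | intermediate
10 | 2-oxo-2H-pyran-5-carbaldehyde | O=CC1=COC(=O)C=C1 | intermediate
11 | 3-bromo-2-oxo-2H-pyran-5-carbaldehyde | O=CC1=COC(=O)C(Br)=C1 | intermediate
12 | 2-oxo-3-(4,4,5,5-tetramethyl-1,3,2-dioxaborolan-2-yl)-2H-pyran-5-carbaldehyde (not isolated) | O=CC1=COC(=O)C(B2OC(C)(C)C(C)(C)O2)=C1 | intermediate
13 | 3-hydroxy-2-oxo-2H-pyran-5-carbaldehyde | O=CC1=COC(=O)C(O)=C1 | intermediate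
14 | 5-formyl-2-oxo-2H-pyran-3-yl 3-methylbutanoate | O=CC1=COC(=O)C(OC(=O)CC(C)C)=C1 | intermediate
15 | [(2R)-2-[7-formyl-4-(3-methylbutanoyloxy)-3-oxo-2-oxabicyclo[2.2.2]octa-5,7-dien-5-yl]oxiran-2-yl]methyl 3-methylbutanoate (not isolated; bridgehead configuration not controlled, both diastereomers give 16) | O=C1OC2C(C=O)=CC1(OC(=O)CC(C)C)C([C@]3(COC(=O)CC(C)C)CO3)=C2 | intermediate
16 | [(2R)-2-[4-formyl-2-(3-methylbutanoyloxy)phenyl]oxiran-2-yl]methyl 3-methylbutanoate | CC(C)CC(=O)OC[C@@]1(c2ccc(C=O)cc2OC(=O)CC(C)C)CO1 | target

Total step count: 9
Longest linear sequence: 5 steps (steps 5, 6, 7, 8 and 9; the alkyne arm, steps 1 to 4 followed by step 9, is equally long)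

**Steps most likely to fail**

Step 9. The cycloaddition may be slow because the dienophile is an inductively deactivated terminal alkyne next to a quaternary carbon. The temperature then needed could rearrange or open the tertiary propargylic oxirane, and the steric clash at the C3 terminus could erode the para regioselectivity. The fallback forms the arene first and the oxirane last; it sets out from 3 and comes back to the route at 16.
- Silylation of 3 (TBSCl, imidazole, DMF) would give tert-butyldimethyl{[2-methylidene-4-(trimethylsilyl)but-3-yn-1-yl]oxy}silane F1.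
- K2CO3 in MeOH would remove only the C-silyl group to give tert-butyldimethyl[(2-methylidenebut-3-yn-1-yl)oxy]silane F2, a cheap and thermally robust enyne that can be used in excess.
- Its cycloaddition with 14 (PhMe, 110–130 °C) and loss of CO2 should give 2-[3-[(tert-butyldimethylsilyl)oxy]prop-1-en-2-yl]-5-formylphenyl 3-methylbutanoate F3. The flat, conjugating vinyl group polarises the alkyne in the required sense. The alkyne is expected to react in preference to the 1,1-disubstituted alkene, whose addition would have to build a quaternary carbon next to the acyloxy-bearing bridgehead.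
- HF·pyridine would then free 5-formyl-2-(3-hydroxyprop-1-en-2-yl)phenyl 3-methylbutanoate F4, a 2-aryl allylic alcohol.
- Epoxidation under the conditions of step 2 (same tartrate) should give 5-formyl-2-[(2S)-2-(hydroxymethyl)oxiran-2-yl]phenyl 3-methylbutanoate F5, and acylation with 5 as in step 3 gives 16.

Step 7. The electron-poor formyl pyrone may be degraded by palladium during borylation, the boronate may undergo protodeboronation, or the oxidant and the liberated amine may attack the aldehyde or C6 of the ring. The fallback puts the oxygen in from the start and the formyl carbon in last; it sets out from 5 and comes back to the route at 14.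
- Purchased 3-hydroxy-2H-pyran-2-one F6 is acylated with 5 (pyridine, CH2Cl2) to 2-oxo-2H-pyran-3-yl 3-methylbutanoate F7.
- Bromination (Br2, CH2Cl2; then Et3N) is expected at C5, the remaining position activated by the ring oxygen and not deactivated by the lactone carbonyl, and would give 5-bromo-2-oxo-2H-pyran-3-yl 3-methylbutanoate F8.
- Palladium-catalysed reductive carbonylation of the C5–Br bond (CO 1 atm, Bu3SnH, Pd(PPh3)4, PhMe, 50 °C) then gives 14.

Step 6. In the formyl pyrone, ionic substitution at C3 may be slow, so that radical bromination of the formyl C–H bond or addition of bromine without clean elimination competes. The fallback brominates before the formyl group exists and adjusts the oxidation level afterwards; it sets out from 8 and comes back to the route at 11.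
- Coumalic acid is brominated at C3 (Br2, AcOH, 60 °C) to 3-bromo-2-oxo-2H-pyran-5-carboxylic acid F9.
- BH3·THF (0 °C) reduces the carboxylic acid chemoselectively in the presence of the lactone and the C–Br bond to 3-bromo-5-(hydroxymethyl)-2H-pyran-2-one F10.
- MnO2 (CH2Cl2, rt) oxidises this allylic-type alcohol to 11.

**Further compounds**
F1 | step 9 | tert-butyldimethyl{[2-methylidene-4-(trimethylsilyl)but-3-yn-1-yl]oxy}silane | C=C(CO[Si](C)(C)C(C)(C)C)C#C[Si](C)(C)C
F2 | step 9 | tert-butyldimethyl[(2-methylidenebut-3-yn-1-yl)oxy]silane | C=C(CO[Si](C)(C)C(C)(C)C)C#C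
F3 | step 9 | 2-[3-[(tert-butyldimethylsilyl)oxy]prop-1-en-2-yl]-5-formylphenyl 3-methylbutanoate | C=C(CO[Si](C)(C)C(C)(C)C)c1ccc(C=O)cc1OC(=O)CC(C)C
F4 | step 9 | 5-formyl-2-(3-hydroxyprop-1-en-2-yl)phenyl 3-methylbutanoate | C=C(CO)c1ccc(C=O)cc1OC(=O)CC(C)C
F5 | step 9 | 5-formyl-2-[(2S)-2-(hydroxymethyl)oxiran-2-yl]phenyl 3-methylbutanoate | OC[C@@]1(c2ccc(C=O)cc2OC(=O)CC(C)C)CO1
F6 | step 7 | 3-hydroxy-2H-pyran-2-one (purchased) | O=C1OC=CC=C1O
F7 | step 7 | 2-oxo-2H-pyran-3-yl 3-methylbutanoate | O=C1OC=CC=C1OC(=O)CC(C)C
F8 | step 7 | 5-bromo-2-oxo-2H-pyran-3-yl 3-methylbutanoate | O=C1OC=C(Br)C=C1OC(=O)CC(C)C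
F9 | step 6 | 3-bromo-2-oxo-2H-pyran-5-carboxylic acid | O=C(O)C1=COC(=O)C(Br)=C1
F10 | step 6 | 3-bromo-5-(hydroxymethyl)-2H-pyran-2-one | OCC1=COC(=O)C(Br)=C1
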